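**Retrosynthetic overview**

1. Feature: in ring A (the benzene ring of the 2H-chromene; O1, C2 gem-dimethyl, C3=C4, C5–OMe, C7–OH, C8-prenyl) the last free carbon, C6, carries the aryl 1,2-diketone between C5–OMe and O7–H. Such a 2-hydroxyaryl 1,2-diketone is a 3-aryl-4-hydroxycoumarin whose C3 has been oxidised and whose lactone carbonyl carbon has been removed as CO2.
2. Endgame: diketone ⇐ benzoin ⇐ 3-hydroxychroman-2,4-dione ⇐ linear pyranocoumarin, by C3 hydroxylation, lactone opening with decarboxylation, oxidation and desilylation.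
3. Key disconnection: pyranocoumarin ⇐ 7-hydroxychromene + bis(2,4,6-trichlorophenyl) arylmalonate; the C6–C bond and a temporary O7–C(=O) lactone ring are made in one thermal operation.
4. Fragments: the chromenol comes from 5-methoxyresorcinol (bis-MOM ether, lithiation and prenylation between the two oxygens, deprotection, annulation with 3-methylbut-2-enal). The malonate comes from 4-hydroxyphenylacetic acid (silylation, dianion carboxylation, active ester).
5. Ring order: pyran ring of the chromene (step 4), then the temporary 2-pyranone ring (step 8), which is opened again in step 10.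

Key step: step 8

Assumption: the target is taken as the open 2-hydroxyaryl 1,2-diketone as drawn; it has no stereocentre, and the two carbinol intermediates on the way to it are handled as racemates.

**Route**

Step 1
Reactants: 1 5-methoxybenzene-1,3-diol (5-methoxyresorcinol)
Product: 2 1-methoxy-3,5-bis(methoxymethoxy)benzene
Conditions: NaH (2.4 equiv), MOMCl (2.4 equiv), DMF, 0 °C → rt
Reagents that add atoms: chloromethyl methyl ether (MOMCl), COCCl
Why: Williamson etherification of both phenoxides with the hard electrophile MOMCl should give the bis-acetal, whose OCH2OMe groups are the directing groups needed in step 2.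

Step 2
Reactants: 2 1-methoxy-3,5-bis(methoxymethoxy)benzene; 3 1-bromo-3-methylbut-2-ene (prenyl bromide)
Product: 5 5-methoxy-1,3-bis(methoxymethoxy)-2-(3-methylbut-2-enyl)benzene, via aryllithium 4 (not isolated)
Conditions: n-BuLi (1.1 equiv), THF, 0 °C; then CuI (10 mol %), 3 (1.2 equiv), −78 °C → rt
Reagents that add atoms: none
Why: Directed ortho-metalation should occur at the carbon flanked by the two chelating OCH2OMe groups (stronger directors than OMe), and the aryllithium, relayed through an arylcopper species, should undergo allylic substitution at the primary carbon of prenyl bromide.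

Step 3
Reactants: 5 5-methoxy-1,3-bis(methoxymethoxy)-2-(3-methylbut-2-enyl)benzene
Product: 6 5-methoxy-2-(3-methylbut-2-enyl)benzene-1,3-diol
Conditions: HCl (3 M aq)/MeOH (1:10), 40 °C, stopped at full conversion
Reagents that add atoms: none
Why: Acid-catalysed acetal exchange with methanol removes both MOM groups as dimethoxymethane, and dilute acid at low temperature is chosen so that Markovnikov addition of the freed phenols to the prenyl alkene (chroman formation) stays slow.

Step 4
Reactants: 6 5-methoxy-2-(3-methylbut-2-enyl)benzene-1,3-diol; 7 3-methylbut-2-enal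
Product: 9 5-methoxy-2,2-dimethyl-8-(3-methylbut-2-enyl)-2H-chromen-7-ol, via quinone methide dienone 8 (not isolated)
Conditions: ethylenediammonium diacetate (10 mol %), 7 (1.05 equiv, slow addition), toluene, 110 °C
Reagents that add atoms: none
Why: Amine-salt-catalysed Knoevenagel-type condensation of the enal at the free carbon ortho to one hydroxyl gives the o-quinone methide dienone, which closes the pyran ring by oxa-6π electrocyclisation; because 6 is symmetrical and the carbon between its hydroxyls is blocked, only one chromene can form.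

Step 5
Reactants: 10 2-(4-hydroxyphenyl)acetic acid
Product: 12 2-[4-(triisopropylsilyloxy)phenyl]acetic acid, via silyl ester 11 (not isolated)
Conditions: TIPSCl (2.3 equiv), imidazole (5 equiv), DMF, rt; then K2CO3 (1.5 equiv), THF/H2O, rt; citric acid to pH 4
Reagents that add atoms: chlorotriisopropylsilane (TIPSCl), CC(C)[Si](Cl)(C(C)C)C(C)C
Why: Imidazole-promoted silylation of phenol and acid followed by mild carbonate hydrolysis of the far more labile silyl ester should leave the hindered aryl silyl ether in place.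

Step 6
Reactants: 12 2-[4-(triisopropylsilyloxy)phenyl]acetic acid
Product: 14 2-[4-(triisopropylsilyloxy)phenyl]propanedioic acid, via dilithium enediolate 13 (not isolated)
Conditions: LiN(i-Pr)2 (2.2 equiv), THF, −78 → 0 °C; CO2 (gas), −78 °C; 1 M HCl, 0 °C; crude acid used directly
Reagents that add atoms: carbon dioxide, O=C=O
Why: Double deprotonation gives the arylacetic acid enediolate (Ivanov-type dianion), whose benzylic carbon is carboxylated by CO2, and cold acidification with direct use of the crude acid avoids decarboxylation of the arylmalonic acid.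

Step 7
Reactants: 14 2-[4-(triisopropylsilyloxy)phenyl]propanedioic acid
Product: 16 bis(2,4,6-trichlorophenyl) 2-[4-(triisopropylsilyloxy)phenyl]propanedioate, via malonyl dichloride 15 (not isolated)
Conditions: (COCl)2 (2.5 equiv), DMF (cat.), CH2Cl2, 0 °C → rt; evaporate; 2,4,6-trichlorophenol (2.1 equiv), pyridine (2.2 equiv), CH2Cl2, −20 °C → rt
Reagents that add atoms: 2,4,6-trichlorophenol, Oc1c(Cl)cc(Cl)cc1Cl
Why: Acid chloride formation under chloroiminium catalysis and acylation of the hindered, acidic phenol in the presence of pyridine should give the active diester without heat or strong acid, so the silyl ether survives.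

Step 8
Reactants: 9 5-methoxy-2,2-dimethyl-8-(3-methylbut-2-enyl)-2H-chromen-7-ol; 16 bis(2,4,6-trichlorophenyl) 2-[4-(triisopropylsilyloxy)phenyl]propanedioate
Product: 20 4-hydroxy-5-methoxy-8,8-dimethyl-10-(3-methylbut-2-enyl)-3-[4-(triisopropylsilyloxy)phenyl]-2H,8H-pyrano[3,2-g]chromen-2-one, via aryloxycarbonyl ketene 17 (not isolated), via mixed malonate 18 (not isolated), via acylketene ester 19 (not isolated)
Conditions: 16 (1.1 equiv), 1,2-dichlorobenzene (0.05 M), 165 °C, Ar
Reagents that add atoms: none
Why: On heating, active ester 16 should expel one 2,4,6-trichlorophenol to give ketene 17, which the only free hydroxyl of 9 (O7–H) captures as mixed malonate 18; a second loss of trichlorophenol gives acylketene ester 19, whose ketene carbon is attacked by C6 of the tethered trioxygenated ring, and the resulting dienone tautomerises to the aromatic 4-hydroxycoumarin 20. The closest known reaction type is the thermal cyclocondensation of phenols with bis(2,4,6-trichlorophenyl) malonates to 4-hydroxycoumarins. The 2-pyranone ring is closed by the C6–C4 bond (coumarin numbering) in an intramolecular Friedel–Crafts-type C-acylation, a 6-exo-dig attack of the arene on the ketene carbon, after the O7–C2 ester bond has been made. No stereocentre is formed. The step needs site selectivity and ring closure in preference to intermolecular diester formation: O7–H is the only hydroxyl, C6 is the only unsubstituted carbon of ring A and is activated by three oxygen substituents while C8 is blocked by the prenyl group, and high dilution in a neutral medium favours cyclisation and spares the prenyl and chromene alkenes.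

Step 9
Reactants: 20 4-hydroxy-5-methoxy-8,8-dimethyl-10-(3-methylbut-2-enyl)-3-[4-(triisopropylsilyloxy)phenyl]-2H,8H-pyrano[3,2-g]chromen-2-one
Product: 22 rac-3-hydroxy-5-methoxy-8,8-dimethyl-10-(3-methylbut-2-enyl)-3-[4-(triisopropylsilyloxy)phenyl]-2H,8H-pyrano[3,2-g]chromene-2,4(3H)-dione, via sodium enolate 21 (not isolated)
Conditions: NaH (1.1 equiv), THF, 0 °C; 2-(benzenesulfonyl)-3-phenyloxaziridine (1.3 equiv), 0 °C → rt; aq NH4Cl
Reagents that add atoms: 2-(benzenesulfonyl)-3-phenyloxaziridine (Davis oxaziridine), O=S(=O)(c1ccccc1)N1OC1c1ccccc1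
Why: The enolate of the vinylogous acid should attack the electrophilic oxygen of the N-sulfonyloxaziridine at C3 (Davis enolate oxidation), a reagent that does not epoxidise the prenyl or chromene alkenes; the new quaternary carbinol centre forms as a racemate and is erased in steps 10 and 11.

Step 10
Reactants: 22 rac-3-hydroxy-5-methoxy-8,8-dimethyl-10-(3-methylbut-2-enyl)-3-[4-(triisopropylsilyloxy)phenyl]-2H,8H-pyrano[3,2-g]chromene-2,4(3H)-dione
Product: 24 rac-2-hydroxy-1-[7-hydroxy-5-methoxy-2,2-dimethyl-8-(3-methylbut-2-enyl)-2H-chromen-6-yl]-2-[4-(triisopropylsilyloxy)phenyl]ethan-1-one, via keto acid 23 (not isolated)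
Conditions: LiOH (3 equiv), degassed THF/H2O (3:1), Ar, 0 °C → rt; then 1 M HCl to pH 3, rt
Reagents that add atoms: none
Why: Hydroxide should open the aryl ester (lactone) at C2, and on acidification the α-hydroxy β-keto acid loses CO2 through its enediol to give the benzoin (saponification followed by β-keto acid decarboxylation); the carbinol centre is racemic and is destroyed in step 11, and either ketol tautomer leads to the same diketone.

Step 11
Reactants: 24 rac-2-hydroxy-1-[7-hydroxy-5-methoxy-2,2-dimethyl-8-(3-methylbut-2-enyl)-2H-chromen-6-yl]-2-[4-(triisopropylsilyloxy)phenyl]ethan-1-one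
Product: 25 1-[7-hydroxy-5-methoxy-2,2-dimethyl-8-(3-methylbut-2-enyl)-2H-chromen-6-yl]-2-[4-(triisopropylsilyloxy)phenyl]ethane-1,2-dione
Conditions: Dess–Martin periodinane (1.3 equiv), CH2Cl2, 0 °C → rt
Reagents that add atoms: none
Why: Dess–Martin oxidation should convert the secondary benzylic α-ketol into the 1,2-diketone under neutral conditions, the O7–H being protected from oxidation by its hydrogen bond to the C6 carbonyl and by full substitution at its ortho and para positions.

Step 12
Reactants: 25 1-[7-hydroxy-5-methoxy-2,2-dimethyl-8-(3-methylbut-2-enyl)-2H-chromen-6-yl]-2-[4-(triisopropylsilyloxy)phenyl]ethane-1,2-dione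
Product: 26 Derrisdione A, 1-[7-hydroxy-5-methoxy-2,2-dimethyl-8-(3-methylbut-2-enyl)-2H-chromen-6-yl]-2-(4-hydroxyphenyl)ethane-1,2-dione
Conditions: Bu4NF (1.1 equiv), AcOH (1.2 equiv), THF, 0 °C
Reagents that add atoms: none
Why: Fluoride-mediated cleavage of the aryl silyl ether, buffered with acetic acid so that the phenoxide and the base-sensitive 1,2-diketone are not exposed to basic fluoride, should release the target.

**Compound list**

1 | 5-methoxybenzene-1,3-diol (5-methoxyresorcinol) | COc1cc(O)cc(O)c1 | starting material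
2 | 1-methoxy-3,5-bis(methoxymethoxy)benzene | COCOc1cc(OC)cc(OCOC)c1 | intermediate
3 | 1-bromo-3-methylbut-2-ene (prenyl bromide) | CC(C)=CCBr | starting material
4 | [4-methoxy-2,6-bis(methoxymethoxy)phenyl]lithium (not isolated) | [Li]c1c(OCOC)cc(OC)cc1OCOC | intermediate
5 | 5-methoxy-1,3-bis(methoxymethoxy)-2-(3-methylbut-2-enyl)benzene | COCOc1cc(OC)cc(OCOC)c1CC=C(C)C | intermediate
6 | 5-methoxy-2-(3-methylbut-2-enyl)benzene-1,3-diol | COc1cc(O)c(CC=C(C)C)c(O)c1 | intermediate
7 | 3-methylbut-2-enal | CC(C)=CC=O | starting material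
8 | (6Z)-3-hydroxy-5-methoxy-2-(3-methylbut-2-enyl)-6-(3-methylbut-2-enylidene)cyclohexa-2,4-dien-1-one (not isolated) | O=C1C(CC=C(C)C)=C(O)C=C(OC)/C1=C/C=C(C)C | intermediate
9 | 5-methoxy-2,2-dimethyl-8-(3-methylbut-2-enyl)-2H-chromen-7-ol | COc1cc(O)c(CC=C(C)C)c2OC(C)(C)C=Cc12 | intermediate
10 | 2-(4-hydroxyphenyl)acetic acid | OC(=O)Cc1ccc(O)cc1 | starting material
11 | triisopropylsilyl 2-[4-(triisopropylsilyloxy)phenyl]acetate (not isolated) | CC(C)[Si](OC(=O)Cc1ccc(O[Si](C(C)C)(C(C)C)C(C)C)cc1)(C(C)C)C(C)C | intermediate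
12 | 2-[4-(triisopropylsilyloxy)phenyl]acetic acid | OC(=O)Cc1ccc(O[Si](C(C)C)(C(C)C)C(C)C)cc1 | intermediate
13 | dilithium 2-[4-(triisopropylsilyloxy)phenyl]ethene-1,1-diolate (not isolated) | [Li]OC(O[Li])=Cc1ccc(O[Si](C(C)C)(C(C)C)C(C)C)cc1 | intermediate
14 | 2-[4-(triisopropylsilyloxy)phenyl]propanedioic acid | OC(=O)C(C(=O)O)c1ccc(O[Si](C(C)C)(C(C)C)C(C)C)cc1 | intermediate
15 | 2-[4-(triisopropylsilyloxy)phenyl]propanedioyl dichloride (not isolated) | O=C(Cl)C(C(=O)Cl)c1ccc(O[Si](C(C)C)(C(C)C)C(C)C)cc1 | intermediate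
16 | bis(2,4,6-trichlorophenyl) 2-[4-(triisopropylsilyloxy)phenyl]propanedioate | O=C(Oc1c(Cl)cc(Cl)cc1Cl)C(C(=O)Oc1c(Cl)cc(Cl)cc1Cl)c1ccc(O[Si](C(C)C)(C(C)C)C(C)C)cc1 | intermediate
17 | 2,4,6-trichlorophenyl 3-oxo-2-[4-(triisopropylsilyloxy)phenyl]prop-2-enoate (not isolated) | O=C=C(C(=O)Oc1c(Cl)cc(Cl)cc1Cl)c1ccc(O[Si](C(C)C)(C(C)C)C(C)C)cc1 | intermediate
18 | rac-1-[5-methoxy-2,2-dimethyl-8-(3-methylbut-2-enyl)-2H-chromen-7-yl] 3-(2,4,6-trichlorophenyl) 2-[4-(triisopropylsilyloxy)phenyl]propanedioate (not isolated) | COc1cc(OC(=O)C(C(=O)Oc2c(Cl)cc(Cl)cc2Cl)c2ccc(O[Si](C(C)C)(C(C)C)C(C)C)cc2)c(CC=C(C)C)c2OC(C)(C)C=Cc12 | intermediate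
19 | 5-methoxy-2,2-dimethyl-8-(3-methylbut-2-enyl)-2H-chromen-7-yl 3-oxo-2-[4-(triisopropylsilyloxy)phenyl]prop-2-enoate (not isolated) | COc1cc(OC(=O)C(=C=O)c2ccc(O[Si](C(C)C)(C(C)C)C(C)C)cc2)c(CC=C(C)C)c2OC(C)(C)C=Cc12 | intermediate
20 | 4-hydroxy-5-methoxy-8,8-dimethyl-10-(3-methylbut-2-enyl)-3-[4-(triisopropylsilyloxy)phenyl]-2H,8H-pyrano[3,2-g]chromen-2-one | COc1c2C=CC(C)(C)Oc2c(CC=C(C)C)c2oc(=O)c(-c3ccc(O[Si](C(C)C)(C(C)C)C(C)C)cc3)c(O)c12 | intermediate
21 | sodium 5-methoxy-8,8-dimethyl-10-(3-methylbut-2-enyl)-2-oxo-3-[4-(triisopropylsilyloxy)phenyl]-2H,8H-pyrano[3,2-g]chromen-4-olate (not isolated) | COc1c2C=CC(C)(C)Oc2c(CC=C(C)C)c2oc(=O)c(-c3ccc(O[Si](C(C)C)(C(C)C)C(C)C)cc3)c([O-])c12.[Na+] | intermediate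
22 | rac-3-hydroxy-5-methoxy-8,8-dimethyl-10-(3-methylbut-2-enyl)-3-[4-(triisopropylsilyloxy)phenyl]-2H,8H-pyrano[3,2-g]chromene-2,4(3H)-dione | COc1c2C=CC(C)(C)Oc2c(CC=C(C)C)c2OC(=O)C(O)(c3ccc(O[Si](C(C)C)(C(C)C)C(C)C)cc3)C(=O)c12 | intermediate
23 | rac-2-hydroxy-3-[7-hydroxy-5-methoxy-2,2-dimethyl-8-(3-methylbut-2-enyl)-2H-chromen-6-yl]-3-oxo-2-[4-(triisopropylsilyloxy)phenyl]propanoic acid (not isolated) | COc1c2C=CC(C)(C)Oc2c(CC=C(C)C)c(O)c1C(=O)C(O)(C(=O)O)c1ccc(O[Si](C(C)C)(C(C)C)C(C)C)cc1 | intermediate
24 | rac-2-hydroxy-1-[7-hydroxy-5-methoxy-2,2-dimethyl-8-(3-methylbut-2-enyl)-2H-chromen-6-yl]-2-[4-(triisopropylsilyloxy)phenyl]ethan-1-one | COc1c2C=CC(C)(C)Oc2c(CC=C(C)C)c(O)c1C(=O)C(O)c1ccc(O[Si](C(C)C)(C(C)C)C(C)C)cc1 | intermediate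
25 | 1-[7-hydroxy-5-methoxy-2,2-dimethyl-8-(3-methylbut-2-enyl)-2H-chromen-6-yl]-2-[4-(triisopropylsilyloxy)phenyl]ethane-1,2-dione | COc1c2C=CC(C)(C)Oc2c(CC=C(C)C)c(O)c1C(=O)C(=O)c1ccc(O[Si](C(C)C)(C(C)C)C(C)C)cc1 | intermediate
26 | Derrisdione A | COc1c2c(c(CC=C(C)C)c(O)c1C(=O)C(=O)c1ccc(O)cc1)OC(C)(C)C=C2 | target

**Step count and risks**

Total step count: 12. Longest linear sequence: 9 steps (steps 1–4 and 8–12, from 5-methoxyresorcinol); the malonate arm (steps 5–7) joins at step 8.

Steps most likely to fail: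

Step 8. At the temperature needed for ketene formation the substrate may degrade before C-acylation: trichlorophenol-promoted addition of O7–H to the prenyl alkene, electrocyclic opening and oligomerisation of the chromene, or arrest at the O-acyl stage with decarboxylation to the arylacetate. The fallback sets out from 9 and 12 and comes back to the route at 24; it makes the C6–acyl bond without the lactone and without heat. Acid 12 is converted with (COCl)2 and catalytic DMF in CH2Cl2 into 2-[4-(triisopropylsilyloxy)phenyl]acetyl chloride F1. Chromenol 9 is deprotonated with EtMgBr in toluene to bromomagnesium 5-methoxy-2,2-dimethyl-8-(3-methylbut-2-enyl)-2H-chromen-7-olate F2, which is C-acylated by F1 at C6 through the magnesium chelate (ortho-selective acylation of magnesium phenoxides). This should give the deoxybenzoin 1-[7-hydroxy-5-methoxy-2,2-dimethyl-8-(3-methylbut-2-enyl)-2H-chromen-6-yl]-2-[4-(triisopropylsilyloxy)phenyl]ethan-1-one F3. Treatment with KN(SiMe3)2 (2.2 equiv, THF, −78 °C) gives the dipotassium phenoxide enolate of this ketone F4, which the Davis oxaziridine hydroxylates at the benzylic carbon; NH4Cl work-up should give benzoin 24, and steps 11 and 12 follow.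

Step 10. Hydroxide may attack the C4 ketone instead of the lactone carbonyl (retro-Claisen cleavage), strip the aryl silyl ether, or leave an enediolate that is oxidised by adventitious air and rearranges in base. The fallback sets out from 20 and comes back at 24; it reverses the order of decarboxylation and oxidation. Coumarin 20 is heated with KOH in aqueous ethanol under argon, the classical alkaline degradation of 3-aryl-4-hydroxycoumarins. This opens the lactone, expels CO2 from the β-keto acid and removes the silyl group, and should give 1-[7-hydroxy-5-methoxy-2,2-dimethyl-8-(3-methylbut-2-enyl)-2H-chromen-6-yl]-2-(4-hydroxyphenyl)ethan-1-one F5. TIPSCl and imidazole in DMF should silylate only the unhindered, non-chelated oxygen of the 4-hydroxyphenyl ring and so give the deoxybenzoin F3 of the preceding fallback. F3 is hydroxylated through its dianion F4 with the Davis oxaziridine to benzoin 24.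

Step 4. The product still has a free phenol with a free ortho carbon, so a second annulation may compete, or the condensation may be slow at the flanked ring carbon and the enal may self-condense. The fallback sets out from 6 and comes back at 9; it builds the pyran ring by a propargyl ether rearrangement instead of an aldehyde condensation. One hydroxyl of symmetrical 6 is etherified with 3-chloro-3-methylbut-1-yne (CuCl2 cat., DBU, MeCN, 0 °C) to give 5-methoxy-3-(2-methylbut-3-yn-2-yloxy)-2-(3-methylbut-2-enyl)phenol F6. Heating F6 in N,N-diethylaniline at about 140 °C should give chromenol 9 by aryl propargyl ether Claisen rearrangement to the only free ortho carbon, 1,5-hydrogen shift and oxa-6π electrocyclisation.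

**Further compounds**

F1 | step 8 | 2-[4-(triisopropylsilyloxy)phenyl]acetyl chloride | O=C(Cl)Cc1ccc(O[Si](C(C)C)(C(C)C)C(C)C)cc1
F2 | step 8 | bromomagnesium 5-methoxy-2,2-dimethyl-8-(3-methylbut-2-enyl)-2H-chromen-7-olate | COc1cc(O[Mg]Br)c(CC=C(C)C)c2OC(C)(C)C=Cc12
F3 | step 8 | 1-[7-hydroxy-5-methoxy-2,2-dimethyl-8-(3-methylbut-2-enyl)-2H-chromen-6-yl]-2-[4-(triisopropylsilyloxy)phenyl]ethan-1-one | COc1c2C=CC(C)(C)Oc2c(CC=C(C)C)c(O)c1C(=O)Cc1ccc(O[Si](C(C)C)(C(C)C)C(C)C)cc1
F4 | step 8 | dipotassium phenoxide enolate of 1-[7-hydroxy-5-methoxy-2,2-dimethyl-8-(3-methylbut-2-enyl)-2H-chromen-6-yl]-2-[4-(triisopropylsilyloxy)phenyl]ethan-1-one | COc1c2C=CC(C)(C)Oc2c(CC=C(C)C)c(O[K])c1C(O[K])=Cc1ccc(O[Si](C(C)C)(C(C)C)C(C)C)cc1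
F5 | step 10 | 1-[7-hydroxy-5-methoxy-2,2-dimethyl-8-(3-methylbut-2-enyl)-2H-chromen-6-yl]-2-(4-hydroxyphenyl)ethan-1-one | COc1c2C=CC(C)(C)Oc2c(CC=C(C)C)c(O)c1C(=O)Cc1ccc(O)cc1
F6 | step 4 | 5-methoxy-3-(2-methylbut-3-yn-2-yloxy)-2-(3-methylbut-2-enyl)phenol | COc1cc(O)c(CC=C(C)C)c(OC(C)(C)C#C)c1
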